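**Strategy**

The strategy rests on disconnecting the C-3a–C-4 bond of the cyclohexene ring (indene numbering), which joins the ring-fusion methine to the quaternary carbon carrying CH3 and CO2H. Because the target is a γ,δ-unsaturated acid (HO2C–C-4–C-3a–C-3=C-2), this bond is formed by a ring-contracting Ireland–Claisen rearrangement: the silyl ketene acetal of a ten-membered allylic lactone collapses in one operation to the cyclohexene, creating C-3a and quaternary C-4 and releasing the free acid. The precursor is a macrolactone holding one E and one Z trisubstituted alkene. Ring-closing metathesis then forms the cyclopentene, and a final hydrozirconation–Negishi coupling converts a propynyl group into the phenyldiene.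

Key step: step 17

Remark: locants C-1 to C-7a are those of the indene skeleton of the target; compounds 10 to 32 are mixtures of epimers at the carbon that becomes C-4, which is harmless because this centre is planarized in step 17.

**Route**

Step 1
Reactants: 1 hex-3-yn-2-one
Product: 2 (2S)-hex-3-yn-2-ol
Conditions: RuCl(p-cymene)[(S,S)-TsNCHPhCHPhNH2] (0.5 mol %), i-PrOH, rt
Reagents that add atoms: none
Why: Noyori asymmetric transfer hydrogenation of an alkynyl methyl ketone, in which the (S,S)-diamine ligand should direct hydride to the face that gives the (S)-carbinol, the alkyne acting as the large π-substituent.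

Step 2
Reactants: 2 (2S)-hex-3-yn-2-ol
Product: 4 (2S,3Z)-4-iodohex-3-en-2-ol, via cyclic alkenylaluminate 3 (not isolated)
Conditions: NaAlH2(OCH2CH2OMe)2, Et2O, 0 °C to rt; then I2, −78 to 0 °C
Reagents that add atoms: iodine, II
Why: hydroxyl-directed trans-hydroalumination of the propargylic alcohol puts aluminium on the distal carbon and iodinolysis proceeds with retention, which should give the Z vinyl iodide while the carbinol centre is untouched.

Step 3
Reactants: 4 (2S,3Z)-4-iodohex-3-en-2-ol; 5 propyne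
Product: 6 (2S,3Z)-4-ethylhept-3-en-5-yn-2-ol
Conditions: PdCl2(PPh3)2 (3 mol %), CuI (6 mol %), Et3N, THF, rt
Reagents that add atoms: none
Why: Sonogashira coupling with retention of alkene geometry, so the propynyl group stays cis to the carbinol carbon.

Step 4
Reactants: 6 (2S,3Z)-4-ethylhept-3-en-5-yn-2-ol; 7 triethyl orthopropionate
Product: 10 ethyl (3S,4E)-3-ethyl-2-methyl-3-(prop-1-yn-1-yl)hex-4-enoate (C-2 epimers), via mixed orthoester 8 (not isolated), via ketene acetal 9 (not isolated)
Conditions: EtCO2H (5 mol %), neat 7, 140 °C, EtOH distilled off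
Reagents that add atoms: none
Why: Johnson–Claisen rearrangement through a chair array with the carbinol methyl equatorial, so that suprafacial 1,3-transfer of the (S)-carbinol chirality should set the quaternary centre (future C-5) and an E alkene, the α-centre being uncontrolled and irrelevant.

Step 5
Reactants: 10 ethyl (3S,4E)-3-ethyl-2-methyl-3-(prop-1-yn-1-yl)hex-4-enoate
Product: 12 ethyl (3S)-3-ethyl-3-formyl-2-methylhex-4-ynoate (C-2 epimers), via ozonide 11 (not isolated)
Conditions: O3, CH2Cl2, −78 °C (Sudan Red 7B end point); then Me2S, −78 °C to rt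
Reagents that add atoms: ozone, [O-][O+]=O
Why: ozonolysis with reductive work-up, in which the disubstituted alkene reacts far faster than the internal alkyne and the aldehyde formed is quaternary at its α-carbon and so cannot epimerize.

Step 6
Reactants: 12 ethyl (3S)-3-ethyl-3-formyl-2-methylhex-4-ynoate; 13 ethyltriphenylphosphonium iodide
Product: 14 ethyl (3R,4Z)-3-ethyl-5-iodo-2-methyl-3-(prop-1-yn-1-yl)hex-4-enoate (C-2 epimers)
Conditions: 13, n-BuLi, THF, rt; I2, −78 °C; NaN(SiMe3)2, −20 °C; then 12, −78 to −20 °C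
Reagents that add atoms: iodine, II
Why: Stork–Zhao olefination, in which the (1-iodoethylidene)phosphorane adds under kinetic control to place iodine cis to the alkyl residue, which should give the Z trisubstituted iodoalkene needed for a ring cis alkene.

Step 7
Reactants: 15 (E)-pent-3-en-2-ol (racemate)
Product: 16 (2S,3E)-pent-3-en-2-ol
Conditions: Candida antarctica lipase B (immobilized), vinyl acetate, hexane, rt, stopped slightly beyond half conversion; separation from the acetate
Reagents that add atoms: none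
Why: lipase-catalysed kinetic resolution (transesterification by a serine hydrolase), in which the enzyme should acylate the (R)-alcohol much faster and leave the (S)-alcohol in high enantiomeric purity.

Step 8
Reactants: 16 (2S,3E)-pent-3-en-2-ol; 17 bromoacetyl bromide
Product: 18 (2S,3E)-pent-3-en-2-yl bromoacetate
Conditions: pyridine, CH2Cl2, −20 to 0 °C
Reagents that add atoms: none
Why: O-acylation of the secondary alcohol by an acyl bromide, which does not involve the carbinol centre.

Step 9
Reactants: 14 ethyl (3R,4Z)-3-ethyl-5-iodo-2-methyl-3-(prop-1-yn-1-yl)hex-4-enoate; 18 (2S,3E)-pent-3-en-2-yl bromoacetate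
Product: 20 1-ethyl 7-[(2S,3E)-pent-3-en-2-yl] (3S,4Z)-3-ethyl-2,5-dimethyl-3-(prop-1-yn-1-yl)hept-4-enedioate (C-2 epimers), via Reformatsky reagent 19 (not isolated)
Conditions: 18, Zn dust (Me3SiCl-activated), THF, rt; then 14, Pd[P(t-Bu)3]2 (3 mol %), THF, rt
Reagents that add atoms: none
Why: Negishi-type coupling of a Reformatsky reagent with an alkenyl iodide, in which oxidative addition of the C–I bond to the bulky zerovalent palladium complex should be much faster than ionization of the secondary allylic ester and the Z geometry is retained.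

Step 10
Reactants: 20 the diester from step 9
Product: 23 (2R,3Z,5S)-7-ethoxy-5-ethyl-3,6-dimethyl-7-oxo-2-[(2R,3E)-pent-3-en-2-yl]-5-(prop-1-yn-1-yl)hept-3-enoic acid (C-6 epimers), via silyl ketene acetal 21 (not isolated), via trimethylsilyl ester 22 (not isolated)
Conditions: LiN(i-Pr)2, Me3SiCl (present from the start), THF/DMPU 4:1, −78 °C; then rt to 45 °C; 1 M HCl
Reagents that add atoms: none
Why: Ireland–Claisen rearrangement, in which the doubly activated CH2 is deprotonated in preference to the hindered α-H of the ethyl ester, DMPU should place the alkenyl group syn to O–Si, and a chair array with the carbinol methyl equatorial transfers the (S)-carbinol chirality to the two new centres (future C-7a and C-1) and gives an E propenyl group.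

Step 11
Reactants: 23 the acid from step 10
Product: 25 ethyl (3S,4Z,6R,7R,8E)-3-ethyl-6-(hydroxymethyl)-2,5,7-trimethyl-3-(prop-1-yn-1-yl)deca-4,8-dienoate (C-2 epimers), via mixed carbonic anhydride 24 (not isolated)
Conditions: i-BuOCOCl, N-methylmorpholine, THF, −15 °C; then NaBH4, H2O, 0 °C
Reagents that add atoms: none
Why: reduction of a mixed carbonic anhydride with NaBH4, which should leave the hindered ethyl ester, the alkenes and the alkyne untouched.

Step 12
Reactants: 25 the alcohol from step 11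
Product: 26 ethyl (3S,4Z,6R,7R,8E)-3-ethyl-6-formyl-2,5,7-trimethyl-3-(prop-1-yn-1-yl)deca-4,8-dienoate (C-2 epimers)
Conditions: Dess–Martin periodinane, pyridine, CH2Cl2, 0 °C; used at once
Reagents that add atoms: none
Why: Dess–Martin oxidation under buffered, non-basic conditions, chosen so that the doubly allylic α-centre of the aldehyde is neither epimerized nor moved into conjugation.

Step 13
Reactants: 26 the aldehyde from step 12; 27 ethyl 2-(triphenylphosphoranylidene)butanoate
Product: 28 diethyl (2E,4S,5Z,7S)-2,7-diethyl-5,8-dimethyl-4-[(2R,3E)-pent-3-en-2-yl]-7-(prop-1-yn-1-yl)nona-2,5-dienedioate (C-8 epimers)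
Conditions: 27 (1.5 equiv), toluene, 70 °C
Reagents that add atoms: none
Why: Wittig olefination with a stabilized α-branched ylide under neutral conditions, expected to give the E trisubstituted enoate with the ester trans to the chain.

Step 14
Reactants: 28 the diester from step 13
Product: 29 ethyl (3S,4Z,6S,7E)-3,8-diethyl-9-hydroxy-2,5-dimethyl-6-[(2R,3E)-pent-3-en-2-yl]-3-(prop-1-yn-1-yl)nona-4,7-dienoate (C-2 epimers)
Conditions: i-Bu2AlH (2.2 equiv), CH2Cl2, −78 °C; aq. potassium sodium tartrate
Reagents that add atoms: none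
Why: i-Bu2AlH 1,2-reduction of the unhindered conjugated ester to the allylic alcohol, the ester flanked by a tertiary and a quaternary carbon being much slower at −78 °C.

Step 15
Reactants: 29 the hydroxy ester from step 14
Product: 30 (3S,4Z,6S,7E)-3,8-diethyl-9-hydroxy-2,5-dimethyl-6-[(2R,3E)-pent-3-en-2-yl]-3-(prop-1-yn-1-yl)nona-4,7-dienoic acid (C-2 epimers)
Conditions: LiOH, THF/MeOH/H2O, 55 °C; then 1 M HCl to pH 3
Reagents that add atoms: lithium hydroxide, [Li+].[OH-]
Why: saponification of the hindered ethyl ester, in which the only base-labile centre is the α-carbon that is already an epimer mixture.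

Step 16
Reactants: 30 the seco acid from step 15
Product: 32 (4S,5Z,7S,8E)-4,9-diethyl-3,6-dimethyl-7-[(2R,3E)-pent-3-en-2-yl]-4-(prop-1-yn-1-yl)-3,4,7,10-tetrahydro-2H-oxecin-2-one (C-3 epimers), via mixed aroyl anhydride 31 (not isolated)
Conditions: 2,4,6-Cl3C6H2COCl, Et3N, THF, rt; then slow addition to DMAP, toluene (1 mM), 80 °C
Reagents that add atoms: none
Why: Yamaguchi macrolactonization at high dilution, in which the Z and E trisubstituted alkenes and the quaternary centre (Thorpe–Ingold effect) should fold the seco acid so that ten-membered ring closure competes with oligomerization.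

Step 17
Reactants: 32 the ten-membered lactone from step 16
Product: 35 (1R,2R,5S,6R)-6-(but-1-en-2-yl)-2-ethyl-1,4-dimethyl-5-[(2R,3E)-pent-3-en-2-yl]-2-(prop-1-yn-1-yl)cyclohex-3-ene-1-carboxylic acid, via silyl ketene acetal 33 (not isolated), via silyl ester 34 (not isolated)
Conditions: LiN(i-Pr)2, t-BuMe2SiCl, THF/DMPU 4:1, −78 °C; then toluene, 90 °C; then 1 M HCl, THF, rt
Reagents that add atoms: none
Why: Kinetic enolization of lactone 32 and O-silylation give ketene acetal 33, whose O–C(OSi)=C / CH2–C(Et)=CH array undergoes a concerted suprafacial [3,3] shift (Ireland–Claisen rearrangement) on heating, and silyl ester 34 is hydrolysed on work-up. The closest known reaction type is the four-atom ring contraction of unsaturated macrolactone silyl ketene acetals to 2-alkenylcycloalkanecarboxylic acids, with the germacrene-to-elemene Cope rearrangement as the model for the ring geometry. The cyclohexene closes by transannular C–C bond formation between the enolate carbon and the distal alkene carbon (formally 6-exo-trig), the ten-membered ring contracting to six while the lactone C–O bond breaks and the butenyl group becomes a side chain. C-3a is set by the E ring alkene and the chair array in which the pentenyl group on the existing centre (future C-7a) is equatorial, and C-4 is set by the ketene acetal geometry (quaternary carbon anti to the ring oxygen), so that CO2H ends trans to the butenyl group and cis to H-3a. The step needs the germacrene-like E,E triene and the chair over the boat: DMPU-assisted enolization should keep the bulky quaternary carbon away from the alkoxy carbon, and both resident centres (pentenyl and ethyl equatorial, slim propynyl axial) favour the same chair. Both α-epimers of 32 should converge on 33, and no other enolizable ester or allylic C–O bond is present, so no regiochemical alternative exists.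

Step 18
Reactants: 35 the cyclohexene acid from step 17
Product: 36 (1R,3aR,4R,5R,7aS)-3,5-diethyl-1,4,7-trimethyl-5-(prop-1-yn-1-yl)-3a,4,5,7a-tetrahydro-1H-indene-4-carboxylic acid
Conditions: second-generation Grubbs catalyst (H2IMes)(PCy3)Cl2Ru=CHPh (5 mol %), CH2Cl2, 40 °C
Reagents that add atoms: none
Why: ring-closing metathesis between the 1,1-disubstituted alkene and the propenyl group with loss of propene, in which the trans-diequatorial side chains close to a trans-fused cyclopentene and the ring trisubstituted alkene and the hindered internal alkyne should not engage.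

Step 19
Reactants: 36 the bicyclic alkyne acid from step 18; 37 (E)-(2-bromovinyl)benzene
Product: 40 (1R,3aR,4R,5S,7aS)-3,5-diethyl-1,4,7-trimethyl-5-[(1E,3E)-2-methyl-4-phenylbuta-1,3-dien-1-yl]-3a,4,5,7a-tetrahydro-1H-indene-4-carboxylic acid, via alkenylzirconocene 38 (not isolated), via alkenylzinc chloride 39 (not isolated)
Conditions: Cp2Zr(H)Cl (2.5 equiv), THF, rt to 40 °C; then ZnCl2, 37, Pd(PPh3)4 (5 mol %), rt; 1 M HCl work-up
Reagents that add atoms: none
Why: syn hydrozirconation should place zirconium on the methyl-bearing alkyne carbon, away from the quaternary centre, and zinc-mediated Negishi coupling with retention at both partners should give the (1E,3E)-diene, the first equivalent of hydride being consumed by the carboxylic acid.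

**Compound list**

1 | hex-3-yn-2-one | CCC#CC(C)=O | starting material
2 | (2S)-hex-3-yn-2-ol | CCC#C[C@H](C)O | intermediate
3 | sodium salt of the cyclic alkenylaluminate from 2 (five-membered C=C–C–O–Al ring, two 2-methoxyethoxy groups on Al) | CCC1=C[C@H](C)O[Al-]1(OCCOC)OCCOC.[Na+] | intermediate
4 | (2S,3Z)-4-iodohex-3-en-2-ol | CC/C(I)=C/[C@H](C)O | intermediate
5 | propyne | CC#C | starting material
6 | (2S,3Z)-4-ethylhept-3-en-5-yn-2-ol | CC/C(C#CC)=C/[C@H](C)O | intermediate
7 | triethyl orthopropionate | CCC(OCC)(OCC)OCC | starting material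
8 | 1,1-diethoxy-1-{[(2S,3Z)-4-ethylhept-3-en-5-yn-2-yl]oxy}propane (mixed orthoester) | CCC(OCC)(OCC)O[C@@H](C)/C=C(\C#CC)CC | intermediate
9 | 1-ethoxy-1-{[(2S,3Z)-4-ethylhept-3-en-5-yn-2-yl]oxy}prop-1-ene (ketene acetal) | CC=C(OCC)O[C@@H](C)/C=C(\C#CC)CC | intermediate
10 | ethyl (3S,4E)-3-ethyl-2-methyl-3-(prop-1-yn-1-yl)hex-4-enoate (C-2 epimers) | CCOC(=O)C(C)[C@@](CC)(C#CC)/C=C/C | intermediate
11 | ozonide (1,2,4-trioxolane) of 10 | CCOC(=O)C(C)[C@@](CC)(C#CC)C1OC(C)OO1 | intermediate
12 | ethyl (3S)-3-ethyl-3-formyl-2-methylhex-4-ynoate (C-2 epimers) | CCOC(=O)C(C)[C@@](CC)(C#CC)C=O | intermediate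
13 | ethyltriphenylphosphonium iodide | CC[P+](c1ccccc1)(c1ccccc1)c1ccccc1.[I-] | starting material
14 | ethyl (3R,4Z)-3-ethyl-5-iodo-2-methyl-3-(prop-1-yn-1-yl)hex-4-enoate (C-2 epimers) | CCOC(=O)C(C)[C@@](CC)(C#CC)/C=C(/C)I | intermediate
15 | (E)-pent-3-en-2-ol (racemate) | C/C=C/C(C)O | starting material
16 | (2S,3E)-pent-3-en-2-ol | C/C=C/[C@H](C)O | intermediate
17 | bromoacetyl bromide | BrCC(Br)=O | starting material
18 | (2S,3E)-pent-3-en-2-yl bromoacetate | C/C=C/[C@H](C)OC(=O)CBr | intermediate
19 | bromo{2-oxo-2-[(2S,3E)-pent-3-en-2-yloxy]ethyl}zinc (Reformatsky reagent) | C/C=C/[C@H](C)OC(=O)C[Zn]Br | intermediate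
20 | 1-ethyl 7-[(2S,3E)-pent-3-en-2-yl] (3S,4Z)-3-ethyl-2,5-dimethyl-3-(prop-1-yn-1-yl)hept-4-enedioate (C-2 epimers) | CCOC(=O)C(C)[C@@](CC)(C#CC)/C=C(/C)CC(=O)O[C@@H](C)/C=C/C | intermediate
21 | trimethylsilyl ketene acetal of 20 at the pentenyl ester (alkenyl group syn to O–Si) | CCOC(=O)C(C)[C@@](CC)(C#CC)/C=C(/C)\C=C(/O[Si](C)(C)C)O[C@@H](C)/C=C/C | intermediate
22 | trimethylsilyl ester of 23 | CCOC(=O)C(C)[C@@](CC)(C#CC)/C=C(/C)[C@@H]([C@H](C)/C=C/C)C(=O)O[Si](C)(C)C | intermediate
23 | (2R,3Z,5S)-7-ethoxy-5-ethyl-3,6-dimethyl-7-oxo-2-[(2R,3E)-pent-3-en-2-yl]-5-(prop-1-yn-1-yl)hept-3-enoic acid (C-6 epimers) | CCOC(=O)C(C)[C@@](CC)(C#CC)/C=C(/C)[C@@H]([C@H](C)/C=C/C)C(=O)O | intermediate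
24 | isobutyl carbonic anhydride of 23 | CCOC(=O)C(C)[C@@](CC)(C#CC)/C=C(/C)[C@@H]([C@H](C)/C=C/C)C(=O)OC(=O)OCC(C)C | intermediate
25 | ethyl (3S,4Z,6R,7R,8E)-3-ethyl-6-(hydroxymethyl)-2,5,7-trimethyl-3-(prop-1-yn-1-yl)deca-4,8-dienoate (C-2 epimers) | CCOC(=O)C(C)[C@@](CC)(C#CC)/C=C(/C)[C@@H]([C@H](C)/C=C/C)CO | intermediate
26 | ethyl (3S,4Z,6R,7R,8E)-3-ethyl-6-formyl-2,5,7-trimethyl-3-(prop-1-yn-1-yl)deca-4,8-dienoate (C-2 epimers) | CCOC(=O)C(C)[C@@](CC)(C#CC)/C=C(/C)[C@@H]([C@H](C)/C=C/C)C=O | intermediate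
27 | ethyl 2-(triphenylphosphoranylidene)butanoate | CCOC(=O)C(CC)=P(c1ccccc1)(c1ccccc1)c1ccccc1 | starting material
28 | diethyl (2E,4S,5Z,7S)-2,7-diethyl-5,8-dimethyl-4-[(2R,3E)-pent-3-en-2-yl]-7-(prop-1-yn-1-yl)nona-2,5-dienedioate (C-8 epimers) | CCOC(=O)C(C)[C@@](CC)(C#CC)/C=C(/C)[C@@H]([C@H](C)/C=C/C)/C=C(/C(=O)OCC)CC | intermediate
29 | ethyl (3S,4Z,6S,7E)-3,8-diethyl-9-hydroxy-2,5-dimethyl-6-[(2R,3E)-pent-3-en-2-yl]-3-(prop-1-yn-1-yl)nona-4,7-dienoate (C-2 epimers) | CCOC(=O)C(C)[C@@](CC)(C#CC)/C=C(/C)[C@@H]([C@H](C)/C=C/C)/C=C(/CO)CC | intermediate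
30 | (3S,4Z,6S,7E)-3,8-diethyl-9-hydroxy-2,5-dimethyl-6-[(2R,3E)-pent-3-en-2-yl]-3-(prop-1-yn-1-yl)nona-4,7-dienoic acid (C-2 epimers) | OC(=O)C(C)[C@@](CC)(C#CC)/C=C(/C)[C@@H]([C@H](C)/C=C/C)/C=C(/CO)CC | intermediate
31 | 2,4,6-trichlorobenzoic anhydride of 30 | O=C(OC(=O)C(C)[C@@](CC)(C#CC)/C=C(/C)[C@@H]([C@H](C)/C=C/C)/C=C(/CO)CC)c1c(Cl)cc(Cl)cc1Cl | intermediate
32 | (4S,5Z,7S,8E)-4,9-diethyl-3,6-dimethyl-7-[(2R,3E)-pent-3-en-2-yl]-4-(prop-1-yn-1-yl)-3,4,7,10-tetrahydro-2H-oxecin-2-one (C-3 epimers) | O=C1OC/C(CC)=C/[C@H]([C@H](C)/C=C/C)/C(C)=C\[C@](CC)(C#CC)C1C | intermediate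
33 | tert-butyldimethylsilyl ketene acetal of 32 (quaternary carbon anti to the ring oxygen) | CC(C)(C)[Si](C)(C)O\C1=C(C)/[C@@](CC)(C#CC)\C=C(C)/[C@@H]([C@H](C)/C=C/C)/C=C(CC)/CO1 | intermediate
34 | tert-butyldimethylsilyl ester of 35 | C=C(CC)[C@H]1[C@H]([C@H](C)/C=C/C)C(C)=C[C@](CC)(C#CC)[C@]1(C)C(=O)O[Si](C)(C)C(C)(C)C | intermediate
35 | (1R,2R,5S,6R)-6-(but-1-en-2-yl)-2-ethyl-1,4-dimethyl-5-[(2R,3E)-pent-3-en-2-yl]-2-(prop-1-yn-1-yl)cyclohex-3-ene-1-carboxylic acid | C=C(CC)[C@H]1[C@H]([C@H](C)/C=C/C)C(C)=C[C@](CC)(C#CC)[C@]1(C)C(=O)O | intermediate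
36 | (1R,3aR,4R,5R,7aS)-3,5-diethyl-1,4,7-trimethyl-5-(prop-1-yn-1-yl)-3a,4,5,7a-tetrahydro-1H-indene-4-carboxylic acid | CCC1=C[C@@H](C)[C@@H]2C(C)=C[C@@](C#CC)(CC)[C@](C)(C(=O)O)[C@@H]12 | intermediate
37 | (E)-(2-bromovinyl)benzene | Br/C=C/c1ccccc1 | starting material
38 | alkenylzirconocene chloride from 36 (carboxyl as zirconocene carboxylate) | CCC1=C[C@@H](C)[C@@H]2C(C)=C[C@@](/C=C(C)/[Zr](Cl)(C3C=CC=C3)C3C=CC=C3)(CC)[C@](C)(C(=O)O[Zr](Cl)(C3C=CC=C3)C3C=CC=C3)[C@@H]12 | intermediate
39 | alkenylzinc chloride from 38 | CCC1=C[C@@H](C)[C@@H]2C(C)=C[C@@](/C=C(C)/[Zn]Cl)(CC)[C@](C)(C(=O)O[Zr](Cl)(C3C=CC=C3)C3C=CC=C3)[C@@H]12 | intermediate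
40 | (1R,3aR,4R,5S,7aS)-3,5-diethyl-1,4,7-trimethyl-5-[(1E,3E)-2-methyl-4-phenylbuta-1,3-dien-1-yl]-3a,4,5,7a-tetrahydro-1H-indene-4-carboxylic acid | CCC1=C[C@@H](C)[C@@H]2C(C)=C[C@@](/C=C(C)/C=C/c3ccccc3)(CC)[C@](C)(C(=O)O)[C@@H]12 | target

**Step count and risks**

Total steps: 19. Longest linear sequence: 17 steps (steps 1 to 6 and 9 to 19); steps 7 and 8 prepare the side reagent 18.

Steps most likely to fail:

1. Step 17. Enolization may give the ketene acetal with the quaternary carbon cis to the ring oxygen, or the rearrangement may pass through a boat array; either process inverts the sense of induction at C-4. The fallback sets out from 29 and closes the same bond on an acyclic ester enolate, free of the macrocycle. The alcohol is converted (MsCl, LiCl, 2,4,6-collidine, DMF) into the allylic chloride ethyl (3S,4Z,6S,7E)-9-chloro-3,8-diethyl-2,5-dimethyl-6-[(2R,3E)-pent-3-en-2-yl]-3-(prop-1-yn-1-yl)nona-4,7-dienoate F1. Treatment with KN(SiMe3)2 in THF at −78 to 0 °C should then bring about an intramolecular SN2′ alkylation (6-exo closure of the C-3a–C-4 bond) to the ethyl ester of 35, ethyl (1R,2R,5S,6R)-6-(but-1-en-2-yl)-2-ethyl-1,4-dimethyl-5-[(2R,3E)-pent-3-en-2-yl]-2-(prop-1-yn-1-yl)cyclohex-3-ene-1-carboxylate F2. Dealkylation with LiI in hot 2,6-lutidine returns to the route at 35.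

2. Step 16. Intermolecular esterification (oligomerization) and acyl transfer at the wrong carbonyl of the hindered mixed anhydride may outrun ten-membered ring closure. The fallback sets out from 30 and activates the alcohol instead of the acid: a Mitsunobu macrolactonization (PPh3, diisopropyl azodicarboxylate, toluene, high dilution, 0 °C to rt) lets the hindered carboxylate attack the primary allylic oxyphosphonium carbon and comes back to the route at 32. No new compound arises on the way (F0).

3. Step 6. Addition of the thermally labile iodo-ylide to the α-quaternary aldehyde may be slow, with decomposition of the ylide and erosion of Z selectivity. The fallback sets out from 12 and builds the alkene geometry by two stereospecific couplings. Corey–Fuchs olefination (CBr4, PPh3, CH2Cl2, 0 °C) gives the 1,1-dibromoalkene ethyl (3R)-5,5-dibromo-3-ethyl-2-methyl-3-(prop-1-yn-1-yl)pent-4-enoate F3. Trans-selective Negishi methylation (MeZnCl, PdCl2[(2-Ph2PC6H4)2O], THF, rt) of the bromine remote from the quaternary carbon gives the Z bromoalkene ethyl (3R,4Z)-5-bromo-3-ethyl-2-methyl-3-(prop-1-yn-1-yl)hex-4-enoate F4. Coupling of F4 with Reformatsky reagent 19 under the conditions of step 9 comes back to the route at 20.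

Further compounds
F1 | step 17 | ethyl (3S,4Z,6S,7E)-9-chloro-3,8-diethyl-2,5-dimethyl-6-[(2R,3E)-pent-3-en-2-yl]-3-(prop-1-yn-1-yl)nona-4,7-dienoate | CCOC(=O)C(C)[C@@](CC)(C#CC)/C=C(/C)[C@@H]([C@H](C)/C=C/C)/C=C(/CCl)CC
F2 | step 17 | ethyl (1R,2R,5S,6R)-6-(but-1-en-2-yl)-2-ethyl-1,4-dimethyl-5-[(2R,3E)-pent-3-en-2-yl]-2-(prop-1-yn-1-yl)cyclohex-3-ene-1-carboxylate | C=C(CC)[C@H]1[C@H]([C@H](C)/C=C/C)C(C)=C[C@](CC)(C#CC)[C@]1(C)C(=O)OCC
F0 | step 16 | none | none
F3 | step 6 | ethyl (3R)-5,5-dibromo-3-ethyl-2-methyl-3-(prop-1-yn-1-yl)pent-4-enoate | CCOC(=O)C(C)[C@@](CC)(C#CC)C=C(Br)Br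
F4 | step 6 | ethyl (3R,4Z)-5-bromo-3-ethyl-2-methyl-3-(prop-1-yn-1-yl)hex-4-enoate | CCOC(=O)C(C)[C@@](CC)(C#CC)/C=C(/C)Br
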